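**Retrosynthetic overview**

1. Locants (farnesane type): ring A = C6–C11 (C7 carries the exocyclic C15 methylene, C10 the bromine, C11 the two methyls); ring B = C1–C6 (C2 Br, C3 Cl and methyl); C6 is the spiro atom. Enabling feature: spiro C6 lies between C7(=C15H2) and quaternary C11, so ring A can be carried as a C6=C7 tetrasubstituted olefin with C15 as a methyl group. This is a π-nucleophile whose ring carbon C6 sits six atoms from C1, the CH2 next to the C2–Br carbon.
2. Key disconnection C1–C6: cationic spirocyclisation of the primary triflate of bromochloro alcohol 16 closes ring B, creates the spiro stereocentre and releases the exocyclic methylene in one operation.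
3. 16 comes from (Z)-allylic alcohol 15 by enantioselective bromochlorination (sets C2 and C3); 15 comes from a B-alkyl Suzuki–Miyaura union (C3–C4 bond) of ring-A diene 11 with (Z)-3-iodobut-2-en-1-ol 13.
4. Ring A (10, 11) comes from geranyl acetate: allylic oxidation, enantioselective bromochlorination, deoxygenation, bromochloride-initiated bromonium cyclisation (C6–C11 bond, carries C10–Br) with carbonate capture, then aldol-type dehydration that fixes the C6=C7 olefin.
5. Order of ring formation: ring A first (step 5), ring B last (step 12).

Key step: step 12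

Assumption: in the two titanium-mediated bromochlorinations and in the epoxidation used in a fallback, the absolute sense of induction follows the catalyst enantiomer; in each case the enantiomer giving the stated configuration is used.

**Route**

Step 1
Reactants: 1 geranyl acetate [(2E)-3,7-dimethylocta-2,6-dien-1-yl acetate]
Product: 2 (2E,6E)-8-hydroxy-3,7-dimethylocta-2,6-dien-1-yl acetate
Conditions: SeO2 (cat.), t-BuOOH, salicylic acid (cat.), CH2Cl2, rt
Reagents that add atoms: tert-butyl hydroperoxide, CC(C)(C)OO
Why: Catalytic SeO2 allylic oxidation (ene reaction then [2,3]-shift) should hydroxylate the (E)-methyl group of the distal, more electron-rich olefin selectively; no stereocentre is formed.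

Step 2
Reactants: 2 (2E,6E)-8-hydroxy-3,7-dimethylocta-2,6-dien-1-yl acetate
Product: 3 (2E,6S,7R)-6-bromo-7-chloro-8-hydroxy-3,7-dimethyloct-2-en-1-yl acetate
Conditions: NBS, ClTi(OiPr)3, chiral tridentate Schiff-base (salicylaldimine amino-alcohol) ligand (20 mol%), hexanes, −20 °C
Reagents that add atoms: N-bromosuccinimide, O=C1CCC(=O)N1Br; chlorotitanium triisopropoxide, CC(C)O[Ti](Cl)(OC(C)C)OC(C)C
Why: Titanium-mediated catalytic enantioselective bromochlorination of an allylic alcohol should add Br and Cl anti across the (E)-olefin with Markovnikov chloride at the tertiary carbon, the ligand fixing the face and so setting 6S and 7R; the allylic-acetate olefin is electron-poor and not bound to titanium, so it should be spared.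

Step 3
Reactants: 3 (2E,6S,7R)-6-bromo-7-chloro-8-hydroxy-3,7-dimethyloct-2-en-1-yl acetate
Product: 5 (2E,6S)-6-bromo-7-chloro-3,7-dimethyloct-2-en-1-ol, via primary triflate 4 (not isolated)
Conditions: Tf2O, pyridine, CH2Cl2, −78 to −20 °C, aqueous wash; then LiBHEt3 (excess), THF, −78 to 0 °C
Reagents that add atoms: none
Why: Sulfonate formation and SN2 hydride displacement (LiBHEt3 is the usual hydride for neopentyl-type sulfonates) should turn CH2OH into the second methyl group, so C7 ceases to be a stereocentre while C6 is untouched; the excess hydride also cleaves the acetate.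

Step 4
Reactants: 5 (2E,6S)-6-bromo-7-chloro-3,7-dimethyloct-2-en-1-ol
Product: 6 tert-butyl (2E,6S)-6-bromo-7-chloro-3,7-dimethyloct-2-en-1-yl carbonate
Conditions: Boc2O, DMAP (cat.), CH2Cl2, rt
Reagents that add atoms: di-tert-butyl dicarbonate, CC(C)(C)OC(=O)OC(=O)OC(C)(C)C
Why: DMAP-catalysed O-acylation should give the tert-butyl carbonate that later acts as the internal oxygen nucleophile; no stereocentre is affected.

Step 5
Reactants: 6 tert-butyl (2E,6S)-6-bromo-7-chloro-3,7-dimethyloct-2-en-1-yl carbonate
Product: 7 (4aR,6S,8aS)-6-bromo-5,5,8a-trimethylhexahydro-4H-1,3-benzodioxin-2-one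
Conditions: HFIP, NaHCO3, rt
Reagents that add atoms: none
Why: Solvolytic ionisation of the tertiary chloride with anchimeric help from bromine should give an enantiopure bromonium ion (bromochloride-initiated bromonium polyene cyclisation), opened at the tertiary carbon by the (E)-olefin through a chair (6-endo) while the carbonate carbonyl captures the tertiary cation with loss of isobutene; the C–Br carbon keeps its configuration and anti addition across the (E)-olefin gives the trans ring fusion.

Step 6
Reactants: 7 (4aR,6S,8aS)-6-bromo-5,5,8a-trimethylhexahydro-4H-1,3-benzodioxin-2-one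
Product: 8 (1S,2R,4S)-4-bromo-2-(hydroxymethyl)-1,3,3-trimethylcyclohexan-1-ol
Conditions: K2CO3, MeOH, rt
Reagents that add atoms: none
Why: Base-catalysed transesterification of the cyclic carbonate with methanol should release the 1,3-diol without touching any stereocentre.

Step 7
Reactants: 8 (1S,2R,4S)-4-bromo-2-(hydroxymethyl)-1,3,3-trimethylcyclohexan-1-ol
Product: 10 (5S)-5-bromo-2,6,6-trimethylcyclohex-1-ene-1-carbaldehyde, via β-hydroxy aldehyde 9 (not isolated)
Conditions: DMP, CH2Cl2, rt; then p-TsOH·H2O (cat.), 40 °C
Reagents that add atoms: none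
Why: Dess–Martin oxidation of the primary alcohol gives a β-hydroxy aldehyde whose acid-catalysed aldol-type dehydration can only give the conjugated enal, so the tetrasubstituted olefin should be placed regiospecifically at C6=C7 (two stereocentres are erased on purpose, the C–Br centre remains).

Step 8
Reactants: 10 (5S)-5-bromo-2,6,6-trimethylcyclohex-1-ene-1-carbaldehyde
Product: 11 (4S)-4-bromo-2-ethenyl-1,3,3-trimethylcyclohex-1-ene
Conditions: Ph3PCH3Br, KOtBu, THF, 0 °C to rt
Reagents that add atoms: methylenetriphenylphosphorane, C=P(c1ccccc1)(c1ccccc1)c1ccccc1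
Why: Wittig methylenation of the hindered enal (well established for the bromine-free parent aldehyde) should give the 1,3-diene; no stereocentre is involved.

Step 9
Reactants: 12 but-2-yn-1-ol
Product: 13 (2Z)-3-iodobut-2-en-1-ol
Conditions: NaAlH2(OCH2CH2OMe)2, THF, 0 °C to rt; then I2, −78 °C
Reagents that add atoms: iodine, II
Why: Hydroxyl-directed trans-hydroalumination of the propargylic alcohol followed by iodination of the vinyl–aluminium bond with retention should give the (Z)-vinyl iodide with iodine cis to CH2OH.

Step 10
Reactants: 11 (4S)-4-bromo-2-ethenyl-1,3,3-trimethylcyclohex-1-ene; 13 (2Z)-3-iodobut-2-en-1-ol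
Product: 15 (2Z)-5-[(5S)-5-bromo-2,6,6-trimethylcyclohex-1-en-1-yl]-3-methylpent-2-en-1-ol, via B-alkyl-9-BBN adduct 14 (not isolated)
Conditions: 9-BBN, THF, rt; then 13, Pd(dppf)Cl2 (cat.), AsPh3, Cs2CO3, DMF/H2O, rt
Reagents that add atoms: none
Why: 9-BBN should hydroborate only the monosubstituted vinyl group (boron at the terminal carbon), and the B-alkyl Suzuki–Miyaura coupling proceeds with retention of olefin geometry to give the (Z)-trisubstituted allylic alcohol; the hindered secondary bromide should be inert to the zerovalent palladium catalyst under these mild conditions.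

Step 11
Reactants: 15 (2Z)-5-[(5S)-5-bromo-2,6,6-trimethylcyclohex-1-en-1-yl]-3-methylpent-2-en-1-ol
Product: 16 (2S,3S)-2-bromo-5-[(5S)-5-bromo-2,6,6-trimethylcyclohex-1-en-1-yl]-3-chloro-3-methylpentan-1-ol
Conditions: NBS, ClTi(OiPr)3, chiral tridentate Schiff-base ligand (20 mol%), hexanes, −20 °C
Reagents that add atoms: N-bromosuccinimide, O=C1CCC(=O)N1Br; chlorotitanium triisopropoxide, CC(C)O[Ti](Cl)(OC(C)C)OC(C)C
Why: The same titanium-mediated enantioselective bromochlorination should add Br (C2) and Cl (tertiary C3) anti across the (Z)-olefin with catalyst control of the face, giving 2S,3S; the titanium-bound allylic alcohol should react faster than the hindered, undirected ring olefin.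

Step 12
Reactants: 16 (2S,3S)-2-bromo-5-[(5S)-5-bromo-2,6,6-trimethylcyclohex-1-en-1-yl]-3-chloro-3-methylpentan-1-ol
Product: 18 target, via primary triflate 17 (not isolated)
Conditions: Tf2O, 2,6-di-tert-butyl-4-methylpyridine, CH2Cl2 (high dilution), −78 to 0 °C
Reagents that add atoms: none
Why: Proposed new method: the alcohol is converted at −78 °C into triflate 17, whose departure is assisted by the anti-periplanar C2 bromine (bromonium character at C1–C2) and by the C6=C7 olefin of ring A, which attacks C1 with its ring carbon C6 to give the spiro tertiary C7 cation, from which the hindered pyridine removes a proton of the C15 methyl. The closest known reaction types are the solvolytic cation–olefin cyclisation of alkenyl sulfonate esters, the bromonium polyene cyclisation started by ionising a vicinal bromochloride, and the acid-induced spirocyclisation of monocyclofarnesyl allyl cations to chamigrenes. Ring B closes through a chair by 6-endo opening of the C1–C2 bromonium unit (6-exo with respect to the ring-A olefin, spiro mode); attack at C2 (five-membered ring) is disfavoured because C2 is neopentyl-like and inductively deactivated by the C3 chlorine. The only new stereocentre, spiro C6, is controlled twice in the same sense: in ring B the bromine must be anti to the incoming C6 and so becomes equatorial, which puts the trans chlorine equatorial and lets the bulky C11 take the equatorial and C7 the axial position; in ring A, C1 adds axially to the face opposite the axial C11 methyl and the C10 bromine. The step needs regioselective proton loss (C15, not C8) and survival of the tertiary chloride; the first is sought with a bulky base that reaches the exposed methyl but not the axial H-8 shielded by ring B, the second with a non-ionising solvent and low temperature.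

**Compound list**

1 | geranyl acetate, (2E)-3,7-dimethylocta-2,6-dien-1-yl acetate | CC(=O)OC/C=C(\C)CCC=C(C)C | starting material
2 | (2E,6E)-8-hydroxy-3,7-dimethylocta-2,6-dien-1-yl acetate | CC(=O)OC/C=C(\C)CC/C=C(\C)CO | intermediate
3 | (2E,6S,7R)-6-bromo-7-chloro-8-hydroxy-3,7-dimethyloct-2-en-1-yl acetate | CC(=O)OC/C=C(\C)CC[C@H](Br)[C@](C)(Cl)CO | intermediate
4 | primary triflate of 3 | CC(=O)OC/C=C(\C)CC[C@H](Br)[C@](C)(Cl)COS(=O)(=O)C(F)(F)F | intermediate
5 | (2E,6S)-6-bromo-7-chloro-3,7-dimethyloct-2-en-1-ol | OC/C=C(\C)CC[C@H](Br)C(C)(C)Cl | intermediate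
6 | tert-butyl (2E,6S)-6-bromo-7-chloro-3,7-dimethyloct-2-en-1-yl carbonate | CC(C)(C)OC(=O)OC/C=C(\C)CC[C@H](Br)C(C)(C)Cl | intermediate
7 | (4aR,6S,8aS)-6-bromo-5,5,8a-trimethylhexahydro-4H-1,3-benzodioxin-2-one | O=C1OC[C@@H]2[C@](C)(CC[C@H](Br)C2(C)C)O1 | intermediate
8 | (1S,2R,4S)-4-bromo-2-(hydroxymethyl)-1,3,3-trimethylcyclohexan-1-ol | OC[C@@H]1[C@@](C)(O)CC[C@H](Br)C1(C)C | intermediate
9 | (1S,3S,6S)-3-bromo-6-hydroxy-2,2,6-trimethylcyclohexane-1-carbaldehyde | O=C[C@@H]1[C@@](C)(O)CC[C@H](Br)C1(C)C | intermediate
10 | (5S)-5-bromo-2,6,6-trimethylcyclohex-1-ene-1-carbaldehyde | O=CC1=C(C)CC[C@H](Br)C1(C)C | intermediate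
11 | (4S)-4-bromo-2-ethenyl-1,3,3-trimethylcyclohex-1-ene | C=CC1=C(C)CC[C@H](Br)C1(C)C | intermediate
12 | but-2-yn-1-ol | CC#CCO | starting material
13 | (2Z)-3-iodobut-2-en-1-ol | OC/C=C(/C)I | intermediate
14 | 9-{2-[(5S)-5-bromo-2,6,6-trimethylcyclohex-1-en-1-yl]ethyl}-9-borabicyclo[3.3.1]nonane | CC1=C(CCB2C3CCCC2CCC3)C(C)(C)[C@@H](Br)CC1 | intermediate
15 | (2Z)-5-[(5S)-5-bromo-2,6,6-trimethylcyclohex-1-en-1-yl]-3-methylpent-2-en-1-ol | OC/C=C(/C)CCC1=C(C)CC[C@H](Br)C1(C)C | intermediate
16 | (2S,3S)-2-bromo-5-[(5S)-5-bromo-2,6,6-trimethylcyclohex-1-en-1-yl]-3-chloro-3-methylpentan-1-ol | CC1=C(CC[C@](C)(Cl)[C@@H](Br)CO)C(C)(C)[C@@H](Br)CC1 | intermediate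
17 | primary triflate of 16 | CC1=C(CC[C@](C)(Cl)[C@@H](Br)COS(=O)(=O)C(F)(F)F)C(C)(C)[C@@H](Br)CC1 | intermediate
18 | 2,10-dibromo-3-chloro-chamigr-7(15)-ene (C2, C3, C6 and C10 all S in the locants used here) | C=C1CC[C@H](Br)C(C)(C)[C@]12CC[C@](C)(Cl)[C@@H](Br)C2 | target

**Step count**

Total: 12 steps. Longest linear sequence: 11 steps (steps 1–8 and 10–12, from geranyl acetate).

**Steps most likely to fail**

Step 12 (Proposed new method). What may go wrong: after ring closure the tertiary C7 cation may lose the proton from C8 instead of C15, so that the double bond ends up inside ring A. The fallback sets out from 16 and comes back at 18. The closure is run as in step 12 and the product is taken on as the endocyclic olefin, 2,10-dibromo-3-chloro-chamigr-7-ene F1. F1 is then isomerised by the classical triplet-sensitised photoprotonation–deprotonation of 1-methylcyclohexenes (hν, p-xylene as sensitiser, tert-butanol with a trace of acid), a known way of moving a six-ring double bond into the exocyclic position against the thermodynamic preference, to give 18. The fallback covers the olefin position only; it still relies on the C1–C6 closure itself.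

Step 5. What may go wrong: attack of the electron-poor allylic-carbonate olefin on the bromonium ion may be slower than chloride return, and the tert-butyl carbonate may be lost before it can capture the cation. The fallback sets out from 5 and comes back at 10; it replaces oxygen capture and dehydration by proton-loss termination and base-mediated convergence. Free alcohol 5 is cyclised in HFIP buffered with NaHCO3 to [(1R,5S)-5-bromo-2,6,6-trimethylcyclohex-2-en-1-yl]methanol F2 (accompanied by its exocyclic olefin isomer, which behaves the same way). Dess–Martin oxidation gives the β,γ-unsaturated aldehyde (1R,5S)-5-bromo-2,6,6-trimethylcyclohex-2-ene-1-carbaldehyde F3, and DBU in the same flask moves the double bond into conjugation through the dienolate to give 10.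

Step 3. What may go wrong: hydride displacement at the neopentyl-like carbon next to the C–Cl centre may be slow, so that halogen migration or reduction of a carbon–halogen bond competes. The fallback sets out from 1 and comes back at 7; it needs no deoxygenation because the bromonium ion is reached from an epoxide.
- Shi epoxidation of the distal olefin of 1 (fructose-derived ketone catalyst, KHSO5, buffered MeCN/H2O, 0 °C) should give (2E)-5-[(2R)-3,3-dimethyloxiran-2-yl]-3-methylpent-2-en-1-yl acetate F4.
- Methanolysis (K2CO3, MeOH) should give (2E)-5-[(2R)-3,3-dimethyloxiran-2-yl]-3-methylpent-2-en-1-ol F5.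
- Boc2O with DMAP should give tert-butyl (2E)-5-[(2R)-3,3-dimethyloxiran-2-yl]-3-methylpent-2-en-1-yl carbonate F6.
- MgBr2·OEt2 should open the epoxide at the tertiary carbon to tert-butyl (2E,6R)-7-bromo-6-hydroxy-3,7-dimethyloct-2-en-1-yl carbonate F7.
- Tf2O with 2,6-di-tert-butyl-4-methylpyridine in CH2Cl2 at −78 °C should give the secondary triflate of F7 F8, which is not isolated. The neighbouring bromine displaces the triflate with inversion to give the same bromonium ion as in step 5, and this closes with carbonate capture to 7.

**Further compounds**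

F1 | step 12 | 2,10-dibromo-3-chloro-chamigr-7-ene (endocyclic C7=C8 isomer of 18) | CC1=CC[C@H](Br)C(C)(C)[C@]12CC[C@](C)(Cl)[C@@H](Br)C2
F2 | step 5 | [(1R,5S)-5-bromo-2,6,6-trimethylcyclohex-2-en-1-yl]methanol | CC1=CC[C@H](Br)C(C)(C)[C@@H]1CO
F3 | step 5 | (1R,5S)-5-bromo-2,6,6-trimethylcyclohex-2-ene-1-carbaldehyde | CC1=CC[C@H](Br)C(C)(C)[C@@H]1C=O
F4 | step 3 | (2E)-5-[(2R)-3,3-dimethyloxiran-2-yl]-3-methylpent-2-en-1-yl acetate | CC(=O)OC/C=C(\C)CC[C@H]1OC1(C)C
F5 | step 3 | (2E)-5-[(2R)-3,3-dimethyloxiran-2-yl]-3-methylpent-2-en-1-ol | OC/C=C(\C)CC[C@H]1OC1(C)C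
F6 | step 3 | tert-butyl (2E)-5-[(2R)-3,3-dimethyloxiran-2-yl]-3-methylpent-2-en-1-yl carbonate | CC(C)(C)OC(=O)OC/C=C(\C)CC[C@H]1OC1(C)C
F7 | step 3 | tert-butyl (2E,6R)-7-bromo-6-hydroxy-3,7-dimethyloct-2-en-1-yl carbonate | CC(C)(C)OC(=O)OC/C=C(\C)CC[C@@H](O)C(C)(C)Br
F8 | step 3 | secondary triflate of F7 | CC(C)(C)OC(=O)OC/C=C(\C)CC[C@@H](OS(=O)(=O)C(F)(F)F)C(C)(C)Br
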